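**Retrosynthetic overview**

1. Target 26 ⇐ desilylation and an O11→O10 1,2-isobutyryl shift ⇐ syn-8,10-diol 24 ⇐ C9–C10 bond by boron aldol of methyl enone 16 [ring–C7(=CH2)–C8(=O)–C9H3] with α-acyloxy aldehyde 21 [O=C10H–C11Me2–O-isobutyryl], the aldolate being reduced in the same flask.
2. Enabling feature: C8(OH)–C9H2–C10(O) is a 1,3-syn dioxygenated chain held between the sp2 carbon C7 (exo-methylene) and the quaternary C11. The C8 ketone can therefore enolise only toward C9, the C10 aldehyde cannot enolise, and O11 sits 1,2 to O10, so the ester it carries can be handed to O10.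
3. 16 ⇐ formaldehyde HWE ⇐ ring dressing (O2 silyl, O3 angelate, orthoester → axial O6 isobutyrate, O5 acetate) ⇐ osmylation of C2=C3 ⇐ Pd-catalysed cis-1,4 opening of vinyl epoxide 4 by ketophosphonate 5 (sets C1, frees O4).
4. 4 ⇐ hydroxyl-directed epoxidation of toluene cis-dihydrodiol 1, whose ring, C4 methyl and C5/C6 carbinol centres map directly onto the target. No carbocycle is formed; two temporary rings are made (C3–C4 oxirane, then the O5/O6 dioxolane orthoester) and opened in that order (steps 3 and 8).
5. 21 ⇐ ozonolysis of the isobutyrate of 2-methylbut-3-en-2-ol.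

Key step: step 13

Remark (locants): target locants are used throughout: ring C1 (side chain), C2, C3, C4 (methyl), C5, C6; chain C7 (exo-methylene carbon), C8, C9, C10, C11; β is the ring face of the C1 side chain, O4, O5 and O6, α the face of O2, O3 and the C4 methyl.
Assumption: 1 is treated as a purchasable chiral-pool compound (product of microbial toluene dioxygenation).
Assumption: the Ipc2BCl enantiomer is taken to be the one whose methyl ketone enol diisopinocampheylborinate attacks the si face of the hindered aldehyde 21.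

**Route**

Step 1
Reactants: 1 (1S,2R)-3-methylcyclohexa-3,5-diene-1,2-diol
Product: 2 3β,4β-epoxy-4α-methylcyclohex-1-ene-5β,6β-diol
Conditions: mCPBA (1.0 equiv), Na2HPO4, CH2Cl2–acetone, −10 to 0 °C
Reagents that add atoms: mCPBA OOC(=O)c1cccc(Cl)c1
Why: Hydroxyl-directed peracid epoxidation: the trisubstituted C3=C4 bond is the more nucleophilic alkene and the allylic C5-OH delivers the peracid by hydrogen bonding to its own (β) face, which sets C3 and C4, while the buffer guards the diene-diol against acid-induced aromatisation.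

Step 2
Reactants: 2 3β,4β-epoxy-4α-methylcyclohex-1-ene-5β,6β-diol; 3 trimethyl orthoisobutyrate
Product: 4 3β,4β-epoxy-5β,6β-O-(1-methoxy-2-methylpropylidene)-4α-methylcyclohex-1-ene
Conditions: 3 (3 equiv), PPTS (2 mol%), CH2Cl2, 0 °C, then Et3N
Reagents that add atoms: none
Why: Acid-catalysed transorthoesterification of a cis-1,2-diol to the 2-alkoxy-1,3-dioxolane, with a catalyst weak enough to spare the vinyl oxirane; the orthoester is both the diol protecting group and the latent O6 isobutyrate.

Step 3
Reactants: 4 3β,4β-epoxy-5β,6β-O-(1-methoxy-2-methylpropylidene)-4α-methylcyclohex-1-ene; 5 dimethyl (2-oxopropyl)phosphonate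
Product: 6 dimethyl [1-(4β-hydroxy-4α-methyl-5β,6β-orthoester-cyclohex-2-en-1β-yl)-2-oxopropyl]phosphonate
Conditions: Pd2(dba)3·CHCl3 (2.5 mol%), dppe (6 mol%), THF, rt to 40 °C
Reagents that add atoms: none
Why: Tsuji–Trost alkylation of a vinyl epoxide under neutral conditions: Pd(0) ionises the allylic C3–O bond from the α face, the C4 alkoxide deprotonates 5, and the soft carbanion attacks the distal terminus C1 anti to palladium (C3 is screened by the quaternary C4), so the new C1–C7 bond is β and cis to O4 (net retention), while C7 forms as a mixture that is erased in step 10.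

Step 4
Reactants: 6 dimethyl [1-(4β-hydroxy-4α-methyl-5β,6β-orthoester-cyclohex-2-en-1β-yl)-2-oxopropyl]phosphonate
Product: 7 2α,3α-diol of 6 (2α,3α,4β-triol)
Conditions: K2OsO4·2H2O (4 mol%), NMO (1.5 equiv), acetone–H2O (5:1), trace pyridine, rt
Reagents that add atoms: N-methylmorpholine N-oxide C[N+]1([O-])CCOCC1; water O
Why: Upjohn dihydroxylation (syn addition): osmium should add to C2=C3 from the α face, anti to the allylic C4 hydroxyl, to the C1 substituent and to the dioxolane, which sets C2 and C3; the slightly basic medium preserves the orthoester.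

Step 5
Reactants: 7 2α,3α-diol of 6 (2α,3α,4β-triol)
Product: 8 2α-O-triethylsilyl ether of 7
Conditions: TESCl (1.05 equiv), imidazole, CH2Cl2–DMF, −30 °C
Reagents that add atoms: chlorotriethylsilane CC[Si](Cl)(CC)CC
Why: Selective silylation of the less hindered equatorial C2-OH: the C3-OH is axial and flanked by the quaternary C4, and the tertiary C4-OH does not react with a silyl chloride at low temperature.

Step 6
Reactants: 9 angelic acid
Product: 10 angelic 2,4,6-trichlorobenzoic anhydride
Conditions: 2,4,6-trichlorobenzoyl chloride, Et3N, toluene, rt; filtered and used crude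
Reagents that add atoms: 2,4,6-trichlorobenzoyl chloride O=C(Cl)c1c(Cl)cc(Cl)cc1Cl
Why: Yamaguchi mixed-anhydride formation by carboxylate acylation at room temperature, without a nucleophilic catalyst, so that the Z alkene is kept.

Step 7
Reactants: 8 2α-O-triethylsilyl ether of 7; 10 angelic 2,4,6-trichlorobenzoic anhydride
Product: 11 3α-O-angeloyl derivative of 8
Conditions: 10 (4 equiv), Et3N, toluene, 80 °C
Reagents that add atoms: none
Why: Yamaguchi-type esterification run without DMAP: the C3 alcohol attacks the unhindered angeloyl carbonyl (the aroyl carbonyl is shielded by two ortho chlorines), the tertiary C4-OH does not compete, the absence of a nucleophilic catalyst avoids Z→E isomerisation to the tiglate, and orthoester and silyl ether are stable to the basic medium.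

Step 8
Reactants: 11 3α-O-angeloyl derivative of 8
Product: 12 6β-O-isobutyryl-5β-hydroxy compound (orthoester opened)
Conditions: PPTS (0.1 equiv), THF–H2O (10:1), 0 °C
Reagents that add atoms: water O
Why: Mild acid hydrolysis of the cyclic orthoester via the 1,3-dioxolan-2-ylium ion and its hemiorthoester: stereoelectronically controlled opening should place the ester on the axial oxygen (O6, axial when the C1 side chain is equatorial) and free the equatorial O5-H, under conditions too mild for the silyl ether.

Step 9
Reactants: 12 6β-O-isobutyryl-5β-hydroxy compound (orthoester opened); 13 acetic anhydride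
Product: 14 5β-O-acetyl derivative of 12
Conditions: Ac2O, pyridine, DMAP (cat.), CH2Cl2, 0 °C
Reagents that add atoms: none
Why: DMAP-catalysed acetylation of the only secondary hydroxyl (O5), done at once so that the axial O6 ester has no time to migrate; the tertiary C4-OH is not acylated under these conditions.

Step 10
Reactants: 14 5β-O-acetyl derivative of 12; 15 formaldehyde
Product: 16 3-(ring-1β-yl)but-3-en-2-one (methyl enone)
Conditions: 37% aq. HCHO (excess), K2CO3, THF, 0 °C to rt
Reagents that add atoms: none
Why: Horner–Wadsworth–Emmons olefination with formaldehyde: the phosphonate carbanion adds to formaldehyde and eliminates dimethyl phosphate to give the 1,1-disubstituted enone, excess formaldehyde suppresses Michael addition of the carbanion to the product, and the C7 stereocentre disappears.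

Step 11
Reactants: 17 2-methylbut-3-en-2-ol; 18 isobutyric anhydride
Product: 19 2-methylbut-3-en-2-yl 2-methylpropanoate
Conditions: Et3N, DMAP (10 mol%), neat, 50 °C
Reagents that add atoms: none
Why: DMAP-catalysed acyl transfer (Steglich-type acylation) to a tertiary allylic alcohol; no stereocentre is involved.

Step 12
Reactants: 19 2-methylbut-3-en-2-yl 2-methylpropanoate
Product: 21 2-methyl-1-oxopropan-2-yl 2-methylpropanoate, via secondary ozonide 20 (not isolated)
Conditions: O3, CH2Cl2, −78 °C; then Me2S, −78 °C to rt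
Reagents that add atoms: ozone [O-][O+]=O
Why: Ozonolysis with reductive work-up cleaves the vinyl group to the non-enolisable α-acyloxy aldehyde; the ester is inert to ozone.

Step 13
Reactants: 16 3-(ring-1β-yl)but-3-en-2-one (methyl enone); 21 2-methyl-1-oxopropan-2-yl 2-methylpropanoate
Product: 24 (8R,10S)-8,10-diol with O11 isobutyrate and O2 silyl ether, via boron dienolate 22 (not isolated), via boron aldolate 23 (not isolated)
Conditions: Ipc2BCl (2.2 equiv, the enantiomer that leads to the 10S aldolate), Et3N (3 equiv), Et2O, 0 °C; 21 (1.5 equiv), −78 to −20 °C; LiBH4, THF, −78 °C; then MeOH, pH 7 buffer, 30% H2O2, 0 °C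
Reagents that add atoms: none
Why: Et3N and Ipc2BCl enolise the C8 methyl ketone on its only enolisable side (C9, since C7 is sp2) to the cross-conjugated boron dienolate 22, which adds to the non-enolisable aldehyde 21 through a cyclic six-membered boron transition state to give aldolate 23; LiBH4 then reduces the boron-chelated C8 carbonyl in the same flask and buffered H2O2 frees the diol. The closest known reaction type is the diisopinocampheylboron aldol of a methyl ketone with in situ LiBH4 reduction of the boron aldolate to a 1,3-syn diol. No ring is closed. C10 (S) is set by the isopinocampheyl ligands through attack on the aldehyde si face, and C8 (R) is set by C10 through external hydride attack on the half-chair boron chelate anti to its pseudo-equatorial C10 substituent (1,3-syn). The step needs 1,2- rather than 1,4-hydride addition to the enone, which boron activation of the carbonyl and −78 °C should secure, and survival of the five esters, which react far more slowly with LiBH4 at −78 °C than a chelated ketone. The hindered tertiary C4-OH may be borylated by the excess reagent and is released again in the oxidative work-up.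

Step 14
Reactants: 24 (8R,10S)-8,10-diol with O11 isobutyrate and O2 silyl ether
Product: 25 (8R,10S)-8,11-diol with O10 isobutyrate and O2 silyl ether
Conditions: DBU (0.2 equiv), CH2Cl2, 0 °C, stopped at full conversion
Reagents that add atoms: none
Why: Base-catalysed intramolecular O→O 1,2-acyl migration through a five-membered cyclic orthoacid intermediate: the strained tertiary ester at O11 should pass to the adjacent secondary O10, the thermodynamically preferred site, faster than it can travel on to O8 through the six-membered pathway; O2 is silylated so the angelate cannot move, and the O5 acetate has only a tertiary neighbour to go to.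

Step 15
Reactants: 25 (8R,10S)-8,11-diol with O10 isobutyrate and O2 silyl ether
Product: 26 target CNP0139270.1
Conditions: HF·pyridine, pyridine, THF, 0 °C
Reagents that add atoms: none
Why: Fluoride-mediated desilylation under buffered, non-basic conditions removes the secondary triethylsilyl ether, so no ester should migrate (in particular not the O3 angelate to the freed cis O2-H) and no stereocentre is touched.

**Compound list**

1 | (1S,2R)-3-methylcyclohexa-3,5-diene-1,2-diol (toluene cis-dihydrodiol; its hydroxyls become O6 and O5) | C1=CC=C(C)[C@@H](O)[C@H]1O | starting material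
2 | 3β,4β-epoxy-4α-methylcyclohex-1-ene-5β,6β-diol (oxirane cis to both hydroxyls) | C1=C[C@H]2O[C@@]2(C)[C@@H](O)[C@H]1O | intermediate
3 | trimethyl orthoisobutyrate (1,1,1-trimethoxy-2-methylpropane) | COC(OC)(OC)C(C)C | starting material
4 | 3β,4β-epoxy-5β,6β-O-(1-methoxy-2-methylpropylidene)-4α-methylcyclohex-1-ene (cyclic orthoester, both epimers at the orthoester carbon) | C1=C[C@H]2O[C@@]2(C)[C@H]3OC(OC)(C(C)C)O[C@@H]13 | intermediate
5 | dimethyl (2-oxopropyl)phosphonate | CC(=O)CP(=O)(OC)OC | starting material
6 | dimethyl [1-(4β-hydroxy-4α-methyl-5β,6β-orthoester-cyclohex-2-en-1β-yl)-2-oxopropyl]phosphonate (epimers at C7) | CC(=O)C(P(=O)(OC)OC)[C@H]1C=C[C@@](C)(O)[C@H]2OC(OC)(C(C)C)O[C@@H]12 | intermediate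
7 | 2α,3α-diol of 6 (2α,3α,4β-triol) | CC(=O)C(P(=O)(OC)OC)[C@H]1[C@H](O)[C@H](O)[C@@](C)(O)[C@H]2OC(OC)(C(C)C)O[C@@H]12 | intermediate
8 | 2α-O-triethylsilyl ether of 7 | CC(=O)C(P(=O)(OC)OC)[C@H]1[C@H](O[Si](CC)(CC)CC)[C@H](O)[C@@](C)(O)[C@H]2OC(OC)(C(C)C)O[C@@H]12 | intermediate
9 | angelic acid, (Z)-2-methylbut-2-enoic acid | C/C=C(/C)C(=O)O | starting material
10 | angelic 2,4,6-trichlorobenzoic anhydride | C/C=C(/C)C(=O)OC(=O)c1c(Cl)cc(Cl)cc1Cl | intermediate
11 | 3α-O-angeloyl derivative of 8 | CC(=O)C(P(=O)(OC)OC)[C@H]1[C@H](O[Si](CC)(CC)CC)[C@H](OC(=O)/C(C)=C\C)[C@@](C)(O)[C@H]2OC(OC)(C(C)C)O[C@@H]12 | intermediate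
12 | 6β-O-isobutyryl-5β-hydroxy compound (orthoester of 11 opened) | CC(=O)C(P(=O)(OC)OC)[C@H]1[C@H](O[Si](CC)(CC)CC)[C@H](OC(=O)/C(C)=C\C)[C@@](C)(O)[C@@H](O)[C@H]1OC(=O)C(C)C | intermediate
13 | acetic anhydride | CC(=O)OC(C)=O | starting material
14 | 5β-O-acetyl derivative of 12 | CC(=O)C(P(=O)(OC)OC)[C@H]1[C@H](O[Si](CC)(CC)CC)[C@H](OC(=O)/C(C)=C\C)[C@@](C)(O)[C@@H](OC(C)=O)[C@H]1OC(=O)C(C)C | intermediate
15 | formaldehyde (37% aqueous) | C=O | starting material
16 | methyl enone, 3-(ring-1β-yl)but-3-en-2-one; ring: 2α-OSiEt3, 3α-O-angeloyl, 4β-OH/4α-Me, 5β-OAc, 6β-O-isobutyryl | CC(=O)C(=C)[C@H]1[C@H](O[Si](CC)(CC)CC)[C@H](OC(=O)/C(C)=C\C)[C@@](C)(O)[C@@H](OC(C)=O)[C@H]1OC(=O)C(C)C | intermediate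
17 | 2-methylbut-3-en-2-ol | C=CC(C)(C)O | starting material
18 | isobutyric anhydride | CC(C)C(=O)OC(=O)C(C)C | starting material
19 | 2-methylbut-3-en-2-yl 2-methylpropanoate | C=CC(C)(C)OC(=O)C(C)C | intermediate
20 | secondary ozonide (1,2,4-trioxolane) of 19 | C1OOC(O1)C(C)(C)OC(=O)C(C)C | intermediate
21 | 2-methyl-1-oxopropan-2-yl 2-methylpropanoate | O=CC(C)(C)OC(=O)C(C)C | intermediate
22 | diisopinocampheylboron dienolate of 16 (O8–B, C8=C9; the SMILES of 22 and 23 omit the stereocentres of the isopinocampheyl ligands) | C=C(OB(C2CC3CC(C2C)C3(C)C)C2CC3CC(C2C)C3(C)C)C(=C)[C@H]1[C@H](O[Si](CC)(CC)CC)[C@H](OC(=O)/C(C)=C\C)[C@@](C)(O)[C@@H](OC(C)=O)[C@H]1OC(=O)C(C)C | intermediate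
23 | diisopinocampheylboron aldolate (10S; C8 ketone, O10–B, O11 isobutyrate) | C=C([C@H]1[C@H](O[Si](CC)(CC)CC)[C@H](OC(=O)/C(C)=C\C)[C@@](C)(O)[C@@H](OC(C)=O)[C@H]1OC(=O)C(C)C)C(=O)C[C@H](OB(C2CC3CC(C2C)C3(C)C)C2CC3CC(C2C)C3(C)C)C(C)(C)OC(=O)C(C)C | intermediate
24 | (8R,10S)-8,10-diol; O11 isobutyrate; O2 triethylsilyl ether | C=C([C@H]1[C@H](O[Si](CC)(CC)CC)[C@H](OC(=O)/C(C)=C\C)[C@@](C)(O)[C@@H](OC(C)=O)[C@H]1OC(=O)C(C)C)[C@H](O)C[C@H](O)C(C)(C)OC(=O)C(C)C | intermediate
25 | (8R,10S)-8,11-diol; O10 isobutyrate; O2 triethylsilyl ether | C=C([C@H]1[C@H](O[Si](CC)(CC)CC)[C@H](OC(=O)/C(C)=C\C)[C@@](C)(O)[C@@H](OC(C)=O)[C@H]1OC(=O)C(C)C)[C@H](O)C[C@H](OC(=O)C(C)C)C(C)(C)O | intermediate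
26 | CNP0139270.1; (1S,2S,3S,4R,5S,6S)-ring and (8R,10S)-chain in the locants above: 2,4,8,11-tetrol, 3-O-angelate, 5-O-acetate, 6-O- and 10-O-isobutyrate | C=C([C@H]1[C@H](O)[C@H](OC(=O)/C(C)=C\C)[C@@](C)(O)[C@@H](OC(C)=O)[C@H]1OC(=O)C(C)C)[C@H](O)C[C@H](OC(=O)C(C)C)C(C)(C)O | target

**Step count and risks**

Total step count: 15. Longest linear sequence: 12 steps (1, 2, 3, 4, 5, 7, 8, 9, 10, 13, 14, 15 from compound 1); step 6 and steps 11–12 are side branches.

Steps most likely to fail:

Step 13. The hindered α-quaternary aldehyde may be attacked with poor enantioface selectivity by the boron dienolate, and hydride may add in conjugate fashion to the enone during the in-flask reduction. Fallback: setting out from 16, silylation with TMSOTf and Et3N (CH2Cl2, −78 °C) should give the bis-silyl dienol ether F1 (C8 enol silane, C4 silyl ether). A Mukaiyama aldol of F1 with 21, promoted by the enantiomer of an N-tosyl-tryptophan-derived B-alkyl oxazaborolidinone that directs si-face attack, with acidic work-up that strips both trimethylsilyl groups, should give the β-hydroxy ketone F2. A separate Narasaka–Prasad reduction (Et2BOMe, NaBH4, THF–MeOH, −78 °C) of F2 should then deliver the syn-diol and come back to the route at 24.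

Step 14. The acyl group may travel on from O10 to the allylic O8 through the six-membered pathway, so that ester positions scramble before the tertiary ester is consumed. Fallback: setting out from 24, selective silylation of the less hindered allylic C8-OH (TESCl, imidazole, CH2Cl2, −40 °C; the C10-OH is neopentyl-like) should give the 2,8-bis-silyl ether F3. With O8 blocked, DBU can only move the ester to O10 and should give the 10-O-isobutyrate F4. HF·pyridine then removes both silyl ethers and the fallback comes back to the route at 26.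

Step 7. The axial C3-OH next to the quaternary C4 may be acylated too slowly by the mixed anhydride, and prolonged heating invites Z→E isomerisation of the angelate and erosion of the orthoester. Fallback: setting out from 8, esterification with the small, linear but-2-ynoic acid (DIC, DMAP cat., CH2Cl2) should give the but-2-ynoate F5. Palladium-catalysed syn-hydrostannation (Bu3SnH, Pd(PPh3)4 cat., THF) should give the α-stannyl (E)-enoate F6, with the β-methyl cis to the ester carbonyl. Stille methylation with retention (MeI, Pd2(dba)3, AsPh3, CuI, DMF) then builds the angelate and comes back to the route at 11.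

**Further compounds**

F1 | step 13 | C8 trimethylsilyl dienol ether of 16 with C4 trimethylsilyl ether | C=C(O[Si](C)(C)C)C(=C)[C@H]1[C@H](O[Si](CC)(CC)CC)[C@H](OC(=O)/C(C)=C\C)[C@@](C)(O[Si](C)(C)C)[C@@H](OC(C)=O)[C@H]1OC(=O)C(C)C
F2 | step 13 | (10S)-10-hydroxy C8 ketone with O11 isobutyrate (aldol adduct) | C=C([C@H]1[C@H](O[Si](CC)(CC)CC)[C@H](OC(=O)/C(C)=C\C)[C@@](C)(O)[C@@H](OC(C)=O)[C@H]1OC(=O)C(C)C)C(=O)C[C@H](O)C(C)(C)OC(=O)C(C)C
F3 | step 14 | 8-O-triethylsilyl ether of 24 | C=C([C@H]1[C@H](O[Si](CC)(CC)CC)[C@H](OC(=O)/C(C)=C\C)[C@@](C)(O)[C@@H](OC(C)=O)[C@H]1OC(=O)C(C)C)[C@H](O[Si](CC)(CC)CC)C[C@H](O)C(C)(C)OC(=O)C(C)C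
F4 | step 14 | 8-O-triethylsilyl ether of 25 | C=C([C@H]1[C@H](O[Si](CC)(CC)CC)[C@H](OC(=O)/C(C)=C\C)[C@@](C)(O)[C@@H](OC(C)=O)[C@H]1OC(=O)C(C)C)[C@H](O[Si](CC)(CC)CC)C[C@H](OC(=O)C(C)C)C(C)(C)O
F5 | step 7 | 3α-O-(but-2-ynoyl) derivative of 8 | CC(=O)C(P(=O)(OC)OC)[C@H]1[C@H](O[Si](CC)(CC)CC)[C@H](OC(=O)C#CC)[C@@](C)(O)[C@H]2OC(OC)(C(C)C)O[C@@H]12
F6 | step 7 | 3α-O-[(E)-2-(tributylstannyl)but-2-enoyl] derivative of 8 | CC(=O)C(P(=O)(OC)OC)[C@H]1[C@H](O[Si](CC)(CC)CC)[C@H](OC(=O)/C([Sn](CCCC)(CCCC)CCCC)=C\C)[C@@](C)(O)[C@H]2OC(OC)(C(C)C)O[C@@H]12
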